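All runs were computed from invented constants; scatter was added.

The target readings in this flask climb fast and then stop rising, and we want to know whether that stop is an end. We have one flask, with these readings and options:

common to all: solid substrate 2.4 M; temperature −20 °C
- theta: the very flask that is asked about, followed so far
- flask: time 25 h

- theta (time / h: target / %): 4.00: 44.2; 8.00: 58.5; 10.0: 61.4; 15.0: 64.9; 20.0: 63.3; 25.0: 62.6

(standard deviation of a reading: 1 percentage point)

- Friday's: at 25 h raise the temperature by 15 K, then wait 8.0 h
- Thursday's: at 25 h take out 90 % of the target then present, then wait 8.0 h
- Wednesday's: change nothing and wait 8.0 h more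

- as a solid, counted per litre of solution: solid substrate
- what is taken out of target is counted as made
- what may be going on: starting material -> intermediate A; intermediate A -> side product; intermediate A -> target; intermediate A <-> intermediate B; intermediate B <-> intermediate C; solid substrate <-> starting material; starting material <-> dormant form
- at the start none of the solid substrate is in solution
- the earlier runs do not show what temperature does; that part of a forecast is a guess

1. target, in percent of the solid substrate first charged, at 25 h
2. which option adds most target ("none" when 2 percentage points or less is all one gets) (Friday's / Thursday's / Wednesday's / none)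
3. target present, with what was taken out counted in, in percent of the solid substrate first charged, after Friday's
4. target present, with what was taken out counted in, in percent of the solid substrate first charged, after Thursday's

We replace the tail by its mean, the readings from 15.0 h on, which gives a plateau of 63.6 %. That is our value for now. Replacing the early curve by its mean pace up to 4.00 h would bring the flask to that plateau in 5.76 h. But the reading at 8.00 h is still 5.1 percentage points short, so the pace falls, and we take a first-order rise instead:

k = ln(plateau / (plateau − c(target) at 4.00 h)) / 4.00 h = 0.297 /h

rise time = ln(2) / k = 2.34 h

The rise time is the time in which c(target) closes half of its distance to the plateau.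

One reading set k, so we test it. At 8.00 h the rise gives 57.7 %, which is 0.82 points from the reading, less than the scatter of 1 point.

By 25 h the flask has had 10.7 rise times, so our fitted rise has 0.038 points left, less than the margin, and Wednesday's looks useless. Thursday's looks the same. The listed steps form target one way and consume none.

But a flat tail tells us what target does, not where the gap of 36.4 % sits. It may be side product, or it may be parked behind the reversible steps, and these target readings do not split it. So we bet on Friday's, with its size a guess below that gap.

The forecast gives 63.5 % now, 64.5 % after Friday's, 63.8 % after Thursday's and best option none, holding that “the flask looks finished”, so it parts from our bet.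

The flask gives 63.1 %, then 74.6 % after Friday's and 63.5 % after Thursday's. Friday's adds 12 points, more than Thursday's 0.45 points or Wednesday's 0.45 points, so the best is Friday's.

    starting material → intermediate A (k = 1.67 × 10⁻⁴ /s, Ea = 80.0 kJ/mol)
    intermediate A → side product (k = 3.99 × 10⁻⁵ /s, Ea = 80.0 kJ/mol)
    intermediate A → target (k = 1.36 × 10⁻⁴ /s, Ea = 83.0 kJ/mol)
    intermediate A ⇌ intermediate B (K = 4.40, k = 4.03 × 10⁻⁵ /s, Ea = 75.0 kJ/mol, ΔH = −55.0 kJ/mol)
    intermediate B ⇌ intermediate C (K = 7.28, k = 3.90 × 10⁻⁵ /s, Ea = 77.0 kJ/mol, ΔH = −53.0 kJ/mol)
    solid substrate ⇌ starting material, rate k6*(cs6 - [starting material]) while solid is left; crystals form when [starting material] > cs6 (solubility = 1.90 M, k = 0.00110 /s)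
    starting material ⇌ dormant form (K = 3.10, k = 7.60 × 10⁻⁶ /s, Ea = 83.0 kJ/mol, ΔH = −29.0 kJ/mol)
    (constants at −20 °C)

In this flask the forward step from intermediate B to intermediate C has a half-life of 4.9 h, twice our rise time. At 25.0 h this flask holds 12.8 % as intermediate C beside 18.5 % as side product.

For the neighbour flask read at 6.0 h, the rise time gives 52.8 %. The computed value there is 54.9 %.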